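If a flask slows down faster than its reagents are used up, one number can carry the gap.

| flask | starting material | coupling partner | catalyst | remark |
|---|---|---|---|---|
| midnight | 0.30 M | 0.14 M | 0.39 mM | run made earlier |
| winter | 0.30 M | 0.21 M | 0.39 mM | run made earlier |
| spring | 0.60 M | 0.285 M | 0.39 mM | run made earlier |
| flask | 0.30 M | 0.285 M | 0.39 mM |  |

| run | time / min | target / % |
|---|---|---|
| midnight | 2.50 | 6 |
| midnight | 5.00 | 17 |
| midnight | 10.0 | 22 |
| midnight | 15.0 | 24 |
| midnight | 30.0 | 37 |
| winter | 2.50 | 12 |
| winter | 5.00 | 21 |
| winter | 10.0 | 29 |
| winter | 15.0 | 34 |
| winter | 30.0 | 49 |
| spring | 6.00 | 22 |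
| spring | 12.0 | 30 |
| spring | 20.0 | 33 |
| spring | 25.0 | 38 |
| spring | 30.0 | 41 |

(each reading ± 1.5 percentage points)

- no earlier run changes the charge of catalyst; that part of a forecast is a guess

- apparent order in catalyst when 10% of the starting material are converted (percent change of the rate of making target for one percent more catalyst charged)

I read that number from the winter run. Its first reading gives 0.0144 M min⁻¹ and its last two give 0.00300 M min⁻¹, so the late rate is 0.208 of the early one. But c(starting material) × c(coupling partner) falls to 0.277 of its early value. Dividing gives 0.752, a reading with the scatter of these points. This is the kept share: the ratio of late to early rate, divided by the same ratio of that product.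

Scaling the winter rate with the coupling partner, I expect the flask to start near 0.0195 M min⁻¹. At that rate I put 10% conversion of the starting material at about 1.54 min. The coupling partner is the limiting reagent, charged below the starting material. From 10% to 70% conversion, the fall in that product takes the flask's rate to 0.0980 of its value at 10%. If the flask keeps the winter run's share, that becomes 0.0737, so I expect a long tail.

The forecast says 0.95: “None of the runs varies the catalyst”. My own guess is one, a little above the forecast, because I expect the flask to pass 10% before the time of the winter run's second reading.

    starting material + coupling partner + catalyst → target + catalyst, rate k1*[starting material]*[coupling partner]*[catalyst]/(1 + ([starting material]/sat1)) (0.830 M, k = 15.0 M⁻² s⁻¹)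
    catalyst ⇌ dormant form (K = 0.820, k = 9.50 × 10⁻⁴ s⁻¹)

The flask gives 1.1, within the forecast's margin, so its rate at 10% follows the catalyst charge nearly in proportion. It reaches that conversion after 1.56 min. At 70% conversion its rate stands at 0.070 of the rate at 10%, and dividing by 0.0980 gives this flask a kept share of 0.714.

The earlier runs and the new flask were computed on assumed constants.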